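## Analysis of the target

The target is a eudesmane-type sesquiterpenoid diester built on a trans-fused decalin. Ring A is C1, C2, C3, C4, C5, C10 and ring B is C5, C6, C7, C8, C9, C10; C11 is the carbinol carbon on C7. The decalin carries four stereocentres: C3 (ester oxygen β, equatorial), C4 (acetoxy α and equatorial, methyl β and axial), C5 (H α) and the quaternary C10 (methyl β). The C4 and C10 methyl groups are therefore 1,3-diaxial on the β face and the C3/C4 oxygens are trans-diequatorial, so a single syn-dihydroxylation cannot deliver them. Two further stereocentres lie in the oxirane of the C3 ester, which is the (2S,3R)-epoxide of tiglic acid with both methyl groups cis. Ring B holds the enone C8(=O)–C7=C6, and C7 bears the free tertiary carbinol C11. C8, C7 and C11 together are the aldol of a ring ketone with acetone, which can undergo retro-aldol cleavage or dehydrate to the 7(11)-enone as long as C6=C7 is missing. The sensitive groups are the glycidic ester, the tertiary acetate beside it, and two tertiary alcohols (on C4 and C11) that must end in different states. The hardest stereochemical point is the C5/C10 relationship, because the two carbon groups on C10 differ little in size. The strategy rests on reading C8(=O)–C7–C11(OH) as the N–O cleavage product of a 2-isoxazoline (C8=N–O–C11, with C7 as ring carbon), formed together with ring B from a C8 nitrile oxide on the C10 arm and the C7=C11 alkene of a prenyl group on C5.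

## Retrosynthetic reasoning

**C6=C7 last.** The enone double bond of 28 is removed first, which leads to the saturated β-hydroxy ketone 27. Dehydrogenation of 27 can only run toward C6, because the other α-carbon, C9, is attached to the quaternary C10. Placing it last keeps the conjugated enone away from the hydride and dihydroxylation steps. The forward reaction has to enolise toward the hindered C7 without eliminating the C11 hydroxyl.

**N–O bond.** 27 is the hydrolysed N–O cleavage product of isoxazoline 25, through imine 26. This cut replaces the retro-aldol-prone β-hydroxy ketone by a heterocycle that tolerates base, hydride, dihydroxylation and acylation. It also hides the C11 hydroxyl, so that the alcohol on C4 is the only free tertiary alcohol when the acetate is introduced. The forward reaction must cleave N–O reductively in the presence of two esters and an oxirane.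

**Acyl groups.** The acetate of 25 is removed to give 24, and the C3 ester bond of 24 is cut to diol 18 and acid 22. The secondary alcohol is acylated before the tertiary one, so no protecting group is needed. Acid 22 goes back to epoxy alcohol 21, allylic alcohol 20 and tiglic acid 19, the (E)-alkene of 19 fixing the cis relationship of the oxirane methyl groups and a Sharpless epoxidation fixing the absolute configuration.

**C3 and C4 oxygens.** The trans-diol 18 is traced to ketol 17 and the cis-diol 16, and 16 to alkene 15. Syn-dihydroxylation from the α face, opposite the axial C10 methyl, sets C4 correctly. C3 is then inverted by oxidation and axial hydride delivery. An epoxide opening was not used because trans-diaxial opening would put the nucleophile on C4 with the wrong configuration.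

**Ring B and the isoxazoline (key disconnection).** In 15 the bonds C7–C8 and O–C11 are cut, which gives nitrile oxide 14, made in the flask from aldoxime 12 through hydroximoyl chloride 13. One carbon–carbon bond and one carbon–oxygen bond close two rings and install C8, C7 and C11 at the final oxidation level. No other disconnection of ring B delivers the masked aldol directly.

**Aldoxime arm.** Oxime 12 comes from aldehyde 11 and alcohol 10, and 10 from hydroboration of the vinyl group of triene 8 through borane 9. The vinyl group is the only monosubstituted alkene of 8, so it can be addressed selectively.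

**C4 methyl and the 3-ene before the cycloaddition.** Triene 8 is traced to enol triflate 7 and ketone 5, through enolate 6. The C4 carbonyl is converted into the methyl-bearing alkene at the monocyclic stage and is not protected. A ketal would expose the epimerisable C5 to acid twice, and triflate formation after the cycloaddition would need a strong base next to the isoxazoline. The ring alkene is a spectator in the key step, and two steps are saved.

**C10 and C5.** Ketone 5 is cut at C10–vinyl and C5–C6, which gives enone 1, Grignard reagent 2 and bromide 3, joined through enolate 4. The conjugate addition sets the absolute configuration at C10 and gives the enolate regiospecifically at C5. The alkylation has to place the prenyl group trans to vinyl; this is the least secure stereochemical element of the route.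

## Alternatives that were turned down

**Alternative 1:** Ring B is cut at C5–C6 and C9–C10 as a Diels–Alder reaction. Diene A1 would add to the cyclic β-keto ester dienophile A2 under a chiral copper bis(oxazoline) Lewis acid (divalent copper, from Cu(OTf)2), giving the cis-fused adduct A3 with the C7=C8 silyl enol ether.
- For: it is convergent, forms two bonds and the C10 quaternary centre in one catalytic enantioselective step, uses two-point binding of the β-keto ester, and leaves a nucleophilic C7 next to the C8 oxygen. On convergence and on catalyst control of C10 it is stronger than the chosen route.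
- Against: A2 is a tetrasubstituted, β,β-disubstituted alkene, so two adjacent quaternary centres have to form in a slow cycloaddition. A3 is necessarily cis-fused and carries an ester on C5 that the target lacks. After its removal C5 is set by protonation next to the C4 ketone, where the angular methyl makes the trans preference small. The side chain would then come from a crossed aldol that gives the free β-hydroxy ketone and two unprotected tertiary alcohols.
- Comparison: the chosen route uses no sacrificial carbon, fixes C5 before ring closure and delivers the aldol already masked. The ester removal, C5 adjustment and aldol of this alternative would cost more steps than the cycloaddition route needs.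

**Alternative 2:** The C5–C10 bond is cut across the ten-membered ring of germacrone A4. A confined chiral Brønsted acid would protonate C1, the C4=C5 alkene would attack the C10 cation, and loss of a C3 proton would give dienone A5.
- For: A4 is commercial and contains all fifteen skeletal carbons. One step gives the trans-decalin with the 3-ene and the C8 ketone, and the trans fusion follows from the chair–chair transannular closure. On step economy this is clearly stronger than the chosen route.
- Against: A4 is achiral and conformationally mobile, so the whole absolute configuration depends on proton transfer to one of two rapidly interconverting enantiomeric conformers, without a covalent handle. The conjugated carbonyl and the C4=C5 alkene are competing basic sites. The final proton can be lost from C3, C15 or C5. A5 still has to be converted from the 7(11)-en-8-one into the 6-en-8-one with a C11 hydroxyl, which again passes through the free β-hydroxy ketone.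
- Comparison: the chosen route fixes the absolute configuration in a ligand-controlled conjugate addition to a simple enone and brings C7, C8 and C11 at the right oxidation level in protected form. It pays for this with a longer sequence.

**Alternative 3:** Rings A and B are cut at C4–C5 and C9–C10. The acyclic α-silyloxy methyl ketone A6 would be activated at the C4 carbonyl by an alkylaluminium dichloride, the (E)-C5=C10 alkene would attack it, and the C10 cation would be trapped by the 2-chloroalkene, giving decalin A7 after hydrolysis.
- For: C3 (from the chiral pool), C4, C5 and C10 are set in one step. The trans fusion is guaranteed by anti addition across the (E)-alkene, and the 3β,4α-diol arrives without inversion. On ring-fusion and ring A stereocontrol it is stronger than the chosen route.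
- Against: A6 needs a longer linear synthesis with a geometrically pure trisubstituted alkene, a chloroalkene terminus and an epimerisable α-silyloxy ketone. Ketone-initiated cyclisations are less dependable than epoxide- or acetal-initiated ones, and chelation of the aluminium between the carbonyl and the silyloxy group could alter the face selectivity at C4. After cyclisation the C7 side chain still requires a crossed aldol on the C8 ketone, with retro-aldol risk and two tertiary alcohols to differentiate.
- Comparison: the total length is similar. The chosen route reaches its cyclisation precursor in six steps and carries the aldol pre-formed and masked. In return it accepts a C3 inversion and weaker control at C5.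

Key step: step 7

Remark on the chemistry: the enantiomer of the chiral carbene ligand in step 1 is taken to be the one that delivers the vinyl group to the face of 1 giving the (3R) centre of 4; α and β denote the faces opposite to and the same as the C10 methyl group.

## Steps

Step 1
Reactants: 1 3-methylcyclohex-2-en-1-one; 2 vinylmagnesium bromide; 3 prenyl bromide (1-bromo-3-methylbut-2-ene)
Product: 5 (2R,3R)-3-ethenyl-3-methyl-2-(3-methylbut-2-en-1-yl)cyclohexan-1-one, via bromomagnesium enolate 4 (not isolated)
Conditions: Cu(OTf)2 (cat.), chiral N-heterocyclic carbene ligand (cat., from its imidazolinium salt), Et2O, −30 °C; then 3, DMPU, −30 °C → rt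
Reagents that add atoms: none
Why: Copper-catalysed asymmetric conjugate addition of a Grignard reagent to a β-substituted cyclic enone sets the quaternary C10 under ligand control and gives the enolate regiospecifically at C5. Alkylation of that enolate by the allylic bromide should go through the half-chair in which the flat vinyl group is axial, the electrophile entering anti to it, so that prenyl ends trans to vinyl and cis to methyl. The minor C5 epimer would be removed by chromatography here, and the ketone is not exposed to equilibrating base afterwards.

Step 2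
Reactants: 5 (2R,3R)-3-ethenyl-3-methyl-2-(3-methylbut-2-en-1-yl)cyclohexan-1-one
Product: 7 (5R,6R)-5-ethenyl-5-methyl-6-(3-methylbut-2-en-1-yl)cyclohex-1-en-1-yl trifluoromethanesulfonate, via lithium enolate 6 (not isolated)
Conditions: LDA, THF, −78 °C; PhNTf2, −78 → 0 °C
Reagents that add atoms: N-phenylbis(trifluoromethanesulfonimide), O=S(=O)(N(c1ccccc1)S(=O)(=O)C(F)(F)F)C(F)(F)F
Why: Kinetic deprotonation by the hindered amide removes a proton from the C3 methylene and not the C5 methine beside the quaternary carbon, and O-sulfonylation of the enolate gives the enol triflate. C5 is never enolised, so its configuration is kept.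

Step 3
Reactants: 7 (5R,6R)-5-ethenyl-5-methyl-6-(3-methylbut-2-en-1-yl)cyclohex-1-en-1-yl trifluoromethanesulfonate
Product: 8 (5R,6S)-5-ethenyl-1,5-dimethyl-6-(3-methylbut-2-en-1-yl)cyclohex-1-ene
Conditions: MeMgBr, Fe(acac)3 (5 mol %), THF/NMP, −30 → 0 °C
Reagents that add atoms: methylmagnesium bromide, C[Mg]Br
Why: Iron-catalysed cross-coupling of an alkenyl triflate with a methyl Grignard reagent replaces the triflate by methyl with retention of the double-bond position, giving the C3=C4 alkene with the C4 methyl group. The isolated alkenes and both stereocentres are untouched.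

Step 4
Reactants: 8 (5R,6S)-5-ethenyl-1,5-dimethyl-6-(3-methylbut-2-en-1-yl)cyclohex-1-ene
Product: 10 2-[(1R,2R)-1,3-dimethyl-2-(3-methylbut-2-en-1-yl)cyclohex-3-en-1-yl]ethan-1-ol, via B-alkyl-9-BBN adduct 9 (not isolated)
Conditions: 9-BBN, THF, 0 °C → rt; then NaOH, H2O2, 0 °C
Reagents that add atoms: hydrogen peroxide, OO
Why: Brown hydroboration with the bulky dialkylborane selects the monosubstituted vinyl group over the two trisubstituted alkenes and places boron on the terminal carbon C8. Oxidation of the C–B bond then gives the primary alcohol.

Step 5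
Reactants: 10 2-[(1R,2R)-1,3-dimethyl-2-(3-methylbut-2-en-1-yl)cyclohex-3-en-1-yl]ethan-1-ol
Product: 11 2-[(1R,2R)-1,3-dimethyl-2-(3-methylbut-2-en-1-yl)cyclohex-3-en-1-yl]acetaldehyde
Conditions: Dess–Martin periodinane, CH2Cl2, 0 °C → rt
Reagents that add atoms: none
Why: Dess–Martin oxidation stops at the aldehyde and leaves the alkenes alone. The aldehyde has no α-stereocentre to lose.

Step 6
Reactants: 11 2-[(1R,2R)-1,3-dimethyl-2-(3-methylbut-2-en-1-yl)cyclohex-3-en-1-yl]acetaldehyde
Product: 12 (1E)-2-[(1R,2R)-1,3-dimethyl-2-(3-methylbut-2-en-1-yl)cyclohex-3-en-1-yl]acetaldehyde oxime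
Conditions: NH2OH·HCl, NaOAc, EtOH/H2O, rt
Reagents that add atoms: hydroxylamine hydrochloride, NO.Cl
Why: Condensation of the aldehyde with hydroxylamine gives the aldoxime. Its C=N geometry is irrelevant because both isomers give the same nitrile oxide.

Step 7
Reactants: 12 (1E)-2-[(1R,2R)-1,3-dimethyl-2-(3-methylbut-2-en-1-yl)cyclohex-3-en-1-yl]acetaldehyde oxime
Product: 15 trans-fused tricyclic isoxazoline (3-ene with 4-methyl; 5α-H; 10β-methyl; 7α-H; C8=N–O–C11 ring with two methyl groups on C11), via hydroximoyl chloride 13 (not isolated), via nitrile oxide 14 (not isolated)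
Conditions: aq. NaOCl (slow addition), Et3N (cat.), CH2Cl2, 0 °C → rt, high dilution
Reagents that add atoms: none
Why: Hypochlorite chlorinates the aldoxime to hydroximoyl chloride 13, the amine removes HCl to give nitrile oxide 14, and 14 adds to the C7=C11 alkene in a concerted suprafacial [3+2] cycloaddition; the closest known reaction type is the intramolecular nitrile oxide–alkene cycloaddition to cyclohexane-fused 2-isoxazolines. Ring B closes through C7–C8 as a six-membered carbocycle in the exo mode (the dipole carbon bonds to the proximal alkene carbon and C11 stays outside the carbocycle), and the isoxazoline closes in the same event through O–C11 as a five-membered ring fused across C7–C8. The one new stereocentre, C7, is set by the chair-like transition state in which the C9 and C6 arms are equatorial on ring A and the C7–C11 bond is equatorial on the forming ring (7α-H); it is removed again in step 17. Regioselectivity is secured by the four-atom tether C9–C10–C5–C6 and by the usual bonding of oxygen to the more substituted alkene terminus. Site selectivity over the C3=C4 ring alkene is secured because addition there would build a strained bridged bicycle. The ring fusion stays trans because C5 and C10 are spectators with trans arms. Slow generation at high dilution keeps the concentration of 14 low against dimerisation.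

Step 8
Reactants: 15 trans-fused tricyclic isoxazoline
Product: 16 3α,4α-diol of 15 (4β-methyl; 5α-H; 7α-H; 10β-methyl)
Conditions: OsO4 (cat.), NMO, acetone/H2O, rt
Reagents that add atoms: N-methylmorpholine N-oxide, C[N+]1([O-])CCOCC1; water, O
Why: Upjohn syn-dihydroxylation of the only C=C bond occurs on the α face, away from the axial C10 methyl group that is 1,3 to C4. This sets C4 with the hydroxyl α and the methyl β, and leaves C3 with an α (axial) hydroxyl to be inverted.

Step 9
Reactants: 16 3α,4α-diol of 15
Product: 17 4α-hydroxy-3-ketone (4β-methyl; 5α-H; 7α-H; 10β-methyl)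
Conditions: IBX, DMSO, rt
Reagents that add atoms: none
Why: IBX oxidises the secondary alcohol of a 1,2-diol to the α-hydroxy ketone without cleaving the C3–C4 bond. The tertiary alcohol and the isoxazoline are inert.

Step 10
Reactants: 17 4α-hydroxy-3-ketone
Product: 18 3β,4α-diol (4β-methyl; 5α-H; 7α-H; 10β-methyl)
Conditions: NaBH4, MeOH, −20 °C
Reagents that add atoms: none
Why: Borohydride reduction delivers hydride axially from the α face, anti to the axial 4β-methyl group that blocks the β face, so the equatorial 3β-alcohol results and C3 is inverted overall. The isoxazoline C=N is not reduced by NaBH4.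

Step 11
Reactants: 19 tiglic acid [(2E)-2-methylbut-2-enoic acid]
Product: 20 (2E)-2-methylbut-2-en-1-ol
Conditions: LiAlH4, Et2O, 0 °C
Reagents that add atoms: none
Why: Hydride reduction of the carboxylic acid gives the allylic alcohol by 1,2-reduction, with the (E)-alkene retained.

Step 12
Reactants: 20 (2E)-2-methylbut-2-en-1-ol
Product: 21 [(2R,3R)-2,3-dimethyloxiran-2-yl]methanol
Conditions: Ti(OiPr)4, D-(−)-diisopropyl tartrate, t-BuOOH, 4 Å MS, CH2Cl2, −20 °C
Reagents that add atoms: tert-butyl hydroperoxide, CC(C)(C)OO
Why: Sharpless asymmetric epoxidation of the allylic alcohol with the D-tartrate delivers oxygen to the face that gives the (2R,3R)-epoxy alcohol. The cis relationship of the two methyl groups follows from the (E)-alkene.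

Step 13
Reactants: 21 [(2R,3R)-2,3-dimethyloxiran-2-yl]methanol
Product: 22 (2S,3R)-2,3-dimethyloxirane-2-carboxylic acid
Conditions: TEMPO (cat.), PhI(OAc)2, MeCN/H2O, rt
Reagents that add atoms: water, O
Why: Nitroxyl-catalysed oxidation takes the primary alcohol through the aldehyde hydrate to the acid under near-neutral conditions that leave the oxirane intact. The descriptor at C2 changes only because the substituent priorities change.

Step 14
Reactants: 18 3β,4α-diol; 22 (2S,3R)-2,3-dimethyloxirane-2-carboxylic acid
Product: 24 3β-[(2S,3R)-2,3-dimethyloxirane-2-carbonyloxy]-4α-ol, via mixed trichlorobenzoic anhydride 23 (not isolated)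
Conditions: 2,4,6-trichlorobenzoyl chloride, Et3N, THF, rt; then 18, DMAP, toluene, rt → 40 °C
Reagents that add atoms: none
Why: Yamaguchi esterification activates the hindered α,α-disubstituted acid as a mixed anhydride, and DMAP transfers the aliphatic acyl group to the secondary equatorial 3β-alcohol. The tertiary C4 alcohol does not react under these conditions, and no stereocentre is touched.

Step 15
Reactants: 24 3β-[(2S,3R)-2,3-dimethyloxirane-2-carbonyloxy]-4α-ol
Product: 25 4α-acetate of 24
Conditions: Ac2O, DMAP, Et3N, CH2Cl2, 40 °C
Reagents that add atoms: acetic anhydride, CC(=O)OC(C)=O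
Why: DMAP-catalysed acyl transfer acetylates the equatorial tertiary alcohol under forcing but non-acidic conditions that the oxirane tolerates. The acetylation is unambiguous because the C11 oxygen is still locked in the isoxazoline.

Step 16
Reactants: 25 4α-acetate of 24
Product: 27 8-keto-11-hydroxy compound (β-hydroxy ketone; 7α-H), via β-hydroxy imine 26 (not isolated)
Conditions: Mo(CO)6, MeCN/H2O, 80 °C
Reagents that add atoms: water, O
Why: Molybdenum hexacarbonyl cleaves the N–O bond of the 2-isoxazoline reductively, and the resulting β-hydroxy imine hydrolyses in the aqueous medium to the β-hydroxy ketone. The conditions are neutral and are expected to spare both esters and the oxirane.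

Step 17
Reactants: 27 8-keto-11-hydroxy compound
Product: 28 CNP0219255.6 [(3S,4S,5R,10R)-4α-acetoxy-11-hydroxy-8-oxoeudesm-6-en-3β-yl (2S,3R)-2,3-dimethyloxirane-2-carboxylate]
Conditions: IBX, 4-methoxypyridine N-oxide, DMSO, rt → 45 °C
Reagents that add atoms: none
Why: IBX dehydrogenation of a ketone proceeds through the enol toward C7 and removes the C6 hydrogen. It can only give the C6=C7 enone, because the other α-carbon, C9, is attached to the quaternary C10. The C7 stereocentre disappears and tertiary alcohols are not oxidised.

## Compound list

1 | 3-methylcyclohex-2-en-1-one | CC1=CC(=O)CCC1 | starting material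
2 | vinylmagnesium bromide | C=C[Mg]Br | starting material
3 | prenyl bromide (1-bromo-3-methylbut-2-ene) | CC(C)=CCBr | starting material
4 | bromomagnesium (3R)-3-ethenyl-3-methylcyclohex-1-en-1-olate | Br[Mg]OC1=C[C@@](C)(C=C)CCC1 | intermediate
5 | (2R,3R)-3-ethenyl-3-methyl-2-(3-methylbut-2-en-1-yl)cyclohexan-1-one | O=C1CCC[C@](C)(C=C)[C@H]1CC=C(C)C | intermediate
6 | lithium (5R,6R)-5-ethenyl-5-methyl-6-(3-methylbut-2-en-1-yl)cyclohex-1-en-1-olate | [Li]OC1=CCC[C@](C)(C=C)[C@H]1CC=C(C)C | intermediate
7 | (5R,6R)-5-ethenyl-5-methyl-6-(3-methylbut-2-en-1-yl)cyclohex-1-en-1-yl trifluoromethanesulfonate | O=S(=O)(OC1=CCC[C@](C)(C=C)[C@H]1CC=C(C)C)C(F)(F)F | intermediate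
8 | (5R,6S)-5-ethenyl-1,5-dimethyl-6-(3-methylbut-2-en-1-yl)cyclohex-1-ene | CC1=CCC[C@](C)(C=C)[C@H]1CC=C(C)C | intermediate
9 | 9-{2-[(1S,2R)-1,3-dimethyl-2-(3-methylbut-2-en-1-yl)cyclohex-3-en-1-yl]ethyl}-9-borabicyclo[3.3.1]nonane | CC1=CCC[C@](C)(CCB2C3CCCC2CCC3)[C@H]1CC=C(C)C | intermediate
10 | 2-[(1R,2R)-1,3-dimethyl-2-(3-methylbut-2-en-1-yl)cyclohex-3-en-1-yl]ethan-1-ol | CC1=CCC[C@](C)(CCO)[C@H]1CC=C(C)C | intermediate
11 | 2-[(1R,2R)-1,3-dimethyl-2-(3-methylbut-2-en-1-yl)cyclohex-3-en-1-yl]acetaldehyde | CC1=CCC[C@](C)(CC=O)[C@H]1CC=C(C)C | intermediate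
12 | (1E)-2-[(1R,2R)-1,3-dimethyl-2-(3-methylbut-2-en-1-yl)cyclohex-3-en-1-yl]acetaldehyde oxime | CC1=CCC[C@](C)(C/C=N/O)[C@H]1CC=C(C)C | intermediate
13 | (1Z)-N-hydroxy-2-[(1R,2R)-1,3-dimethyl-2-(3-methylbut-2-en-1-yl)cyclohex-3-en-1-yl]ethanimidoyl chloride | CC1=CCC[C@](C)(C/C(Cl)=N/O)[C@H]1CC=C(C)C | intermediate
14 | 2-[(1R,2R)-1,3-dimethyl-2-(3-methylbut-2-en-1-yl)cyclohex-3-en-1-yl]acetonitrile N-oxide | CC1=CCC[C@](C)(CC#[N+][O-])[C@H]1CC=C(C)C | intermediate
15 | trans-fused tricyclic isoxazoline: 4,10-dimethyl-3-ene decalin (5α-H, 10β-methyl) whose C8 is the C=N carbon and C7 (7α-H) the ring carbon of a 4,5-dihydroisoxazole with O on C11 and two methyl groups on C11 [(3aS,4aR,8aR)-3,3,5,8a-tetramethyl-3,3a,4,4a,7,8,8a,9-octahydronaphtho[2,3-c][1,2]oxazole] | CC1=CCC[C@]2(C)CC3=NOC(C)(C)[C@H]3C[C@H]21 | intermediate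
16 | 3α,4α-diol of 15 (3α-OH, 4α-OH, 4β-methyl, 5α-H, 7α-H, 10β-methyl) | O[C@]1(C)[C@H](O)CC[C@]2(C)CC3=NOC(C)(C)[C@H]3C[C@H]21 | intermediate
17 | 4α-hydroxy-3-ketone (4β-methyl, 5α-H, 7α-H, 10β-methyl; isoxazoline as in 15) | O[C@]1(C)C(=O)CC[C@]2(C)CC3=NOC(C)(C)[C@H]3C[C@H]21 | intermediate
18 | 3β,4α-diol (3β-OH, 4α-OH, 4β-methyl, 5α-H, 7α-H, 10β-methyl; isoxazoline as in 15) | O[C@]1(C)[C@@H](O)CC[C@]2(C)CC3=NOC(C)(C)[C@H]3C[C@H]21 | intermediate
19 | tiglic acid [(2E)-2-methylbut-2-enoic acid] | C/C=C(\C)C(=O)O | starting material
20 | (2E)-2-methylbut-2-en-1-ol | C/C=C(\C)CO | intermediate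
21 | [(2R,3R)-2,3-dimethyloxiran-2-yl]methanol | OC[C@@]1(C)O[C@@H]1C | intermediate
22 | (2S,3R)-2,3-dimethyloxirane-2-carboxylic acid | OC(=O)[C@@]1(C)O[C@@H]1C | intermediate
23 | (2S,3R)-2,3-dimethyloxirane-2-carboxylic 2,4,6-trichlorobenzoic anhydride | O=C(OC(=O)c1c(Cl)cc(Cl)cc1Cl)[C@@]1(C)O[C@@H]1C | intermediate
24 | 3β-[(2S,3R)-2,3-dimethyloxirane-2-carbonyloxy]-4α-ol (4β-methyl, 5α-H, 7α-H, 10β-methyl; isoxazoline as in 15) | O[C@]1(C)[C@@H](OC(=O)[C@@]4(C)O[C@@H]4C)CC[C@]2(C)CC3=NOC(C)(C)[C@H]3C[C@H]21 | intermediate
25 | 4α-acetate of 24 | CC(=O)O[C@]1(C)[C@@H](OC(=O)[C@@]4(C)O[C@@H]4C)CC[C@]2(C)CC3=NOC(C)(C)[C@H]3C[C@H]21 | intermediate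
26 | 8-imino-11-hydroxy compound (N–O cleaved 25; 7α-H) | CC(=O)O[C@]1(C)[C@@H](OC(=O)[C@@]3(C)O[C@@H]3C)CC[C@]2(C)CC(=N)[C@@H](C(C)(C)O)C[C@H]21 | intermediate
27 | 8-keto-11-hydroxy compound (4α-acetoxy, 3β-epoxy ester, 5α-H, 7α-H, 10β-methyl) | CC(=O)O[C@]1(C)[C@@H](OC(=O)[C@@]3(C)O[C@@H]3C)CC[C@]2(C)CC(=O)[C@@H](C(C)(C)O)C[C@H]21 | intermediate
28 | CNP0219255.6, (3S,4S,5R,10R)-4α-acetoxy-11-hydroxy-8-oxoeudesm-6-en-3β-yl (2S,3R)-2,3-dimethyloxirane-2-carboxylate | CC(=O)O[C@]1(C)[C@@H](OC(=O)[C@@]2(C)O[C@@H]2C)CC[C@]2(C)CC(=O)C(C(C)(C)O)=C[C@H]21 | target

## Step count and least certain steps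

Total step count: 17. Longest linear sequence: 14 steps (steps 1–10 and 14–17, from 1 to 28); acid 22 is made in parallel in 3 steps (11–13).

**Step 7 (key step).**
- What may go wrong: the reacting conformer with both arms equatorial is disfavoured by allylic strain between the C4 methyl group and C6. Ring closure may therefore be slow enough for dimerisation of the nitrile oxide to furoxans and for electrophilic chlorination of the two trisubstituted alkenes by hypochlorite to compete.
- Fallback: the nitrile oxide is generated without any oxidant. The route is left at alcohol 10, which is converted with I2, PPh3 and imidazole into the primary iodide F1. Displacement with NaNO2 in DMF gives the primary nitro compound F2. Mukaiyama dehydration of F2 with phenyl isocyanate and catalytic Et3N at high dilution gives the same nitrile oxide 14, which cyclises to 15, where the route is rejoined.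

**Step 1.**
- What may go wrong: facial selectivity in the alkylation of the magnesium enolate may be poor, because methyl and vinyl on the neighbouring quaternary carbon differ little. The prenyl group would then enter on both faces and a large share of the C5 epimer would form.
- Fallback: C5 is corrected thermodynamically after ring B exists, where the two ring-fusion isomers can be separated and the wrong one recycled. It sets out from 5, used as the mixture of C5 epimers.
  - 5 is protected with 1,2-bis(trimethylsilyloxy)ethane and catalytic TMSOTf at −78 °C as the dioxolane F3.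
  - F3 is taken through 9-BBN hydroboration/oxidation to alcohol F4, Dess–Martin oxidation to aldehyde F5 and oximation to oxime F6.
  - Hypochlorite cycloaddition gives the ketal isoxazoline F7 together with its cis-fused isomer.
  - Mild aqueous acid releases the tricyclic ketone F8, in which C5 is α to the C4 carbonyl. Equilibration with NaOMe in MeOH is expected to leave the trans-fused ketone as at least a major component, since the C10 methyl loses one syn-axial partner to the carbonyl. The cis isomer is separated and resubmitted.
  - Kinetic triflation of F8 (KHMDS, PhNTf2, −78 °C) gives the enol triflate F9, and iron-catalysed methylation of F9 gives 15, where the route is rejoined.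

**Step 16.**
- What may go wrong: at 80 °C in aqueous acetonitrile the liberated β-hydroxy ketone may undergo retro-aldol cleavage or dehydration, and the glycidic ester may be opened or deoxygenated by the low-valent metal.
- Fallback: the N–O cleavage and the dehydrogenation are carried out before the epoxy ester is attached. It sets out from diol 18.
  - The secondary alcohol of 18 is silylated (TESCl, imidazole) to the 3β-triethylsilyl ether F10, and the tertiary alcohol is acetylated (Ac2O, DMAP) to the acetate F11.
  - Mo(CO)6 in aqueous MeCN gives the β-hydroxy ketone F12, and IBX gives the enone F13.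
  - HF·pyridine removes the silyl group to give the 3β-hydroxy enone F14.
  - F14 is esterified at once with acid 22 under Yamaguchi conditions; the secondary alcohol reacts in preference to the tertiary C11 alcohol. This gives 28, where the route is rejoined.

**Step 17.**
- What may go wrong: enolisation toward the hindered C7 may be too slow, and the warm, slightly acidic IBX medium may eliminate the C11 hydroxyl toward the 7(11)-enone.
- Fallback: a Saegusa–Ito dehydrogenation through a silyl enol ether. It sets out from 27, which with TMSOTf and Et3N at −78 → 0 °C gives the bis-silylated C7=C8 enol ether F15. The regioisomeric C8=C9 enol ether cannot eliminate, because C10 has no hydrogen, and returns 27 on work-up. Pd(OAc)2 in MeCN converts F15 into the C11 trimethylsilyl ether of the enone F16, and citric acid in MeOH removes the silyl group to give 28, where the route is rejoined.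

## Further compounds

F1 | step 7 | (5R,6R)-5-(2-iodoethyl)-1,5-dimethyl-6-(3-methylbut-2-en-1-yl)cyclohex-1-ene | CC1=CCC[C@](C)(CCI)[C@H]1CC=C(C)C
F2 | step 7 | (5R,6R)-1,5-dimethyl-6-(3-methylbut-2-en-1-yl)-5-(2-nitroethyl)cyclohex-1-ene | CC1=CCC[C@](C)(CC[N+](=O)[O-])[C@H]1CC=C(C)C
F3 | step 1 | (6R,7R)-7-ethenyl-7-methyl-6-(3-methylbut-2-en-1-yl)-1,4-dioxaspiro[4.5]decane | O1CCOC12CCC[C@](C)(C=C)[C@H]2CC=C(C)C
F4 | step 1 | 2-[(6R,7R)-7-methyl-6-(3-methylbut-2-en-1-yl)-1,4-dioxaspiro[4.5]decan-7-yl]ethan-1-ol | O1CCOC12CCC[C@](C)(CCO)[C@H]2CC=C(C)C
F5 | step 1 | 2-[(6R,7R)-7-methyl-6-(3-methylbut-2-en-1-yl)-1,4-dioxaspiro[4.5]decan-7-yl]acetaldehyde | O1CCOC12CCC[C@](C)(CC=O)[C@H]2CC=C(C)C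
F6 | step 1 | (1E)-2-[(6R,7R)-7-methyl-6-(3-methylbut-2-en-1-yl)-1,4-dioxaspiro[4.5]decan-7-yl]acetaldehyde oxime | O1CCOC12CCC[C@](C)(C/C=N/O)[C@H]2CC=C(C)C
F7 | step 1 | trans-fused tricyclic isoxazoline with C4 ethylene ketal (5α-H, 7α-H, 10β-methyl) | O1CCOC12CCC[C@]3(C)CC4=NOC(C)(C)[C@H]4C[C@H]32
F8 | step 1 | trans-fused tricyclic isoxazoline C4 ketone (5α-H, 7α-H, 10β-methyl) | O=C1CCC[C@]2(C)CC3=NOC(C)(C)[C@H]3C[C@H]21
F9 | step 1 | C3=C4 enol triflate of F8 | O=S(=O)(OC1=CCC[C@]2(C)CC3=NOC(C)(C)[C@H]3C[C@H]21)C(F)(F)F
F10 | step 16 | 3β-triethylsilyl ether of 18 | O[C@]1(C)[C@@H](O[Si](CC)(CC)CC)CC[C@]2(C)CC3=NOC(C)(C)[C@H]3C[C@H]21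
F11 | step 16 | 4α-acetate of F10 | CC(=O)O[C@]1(C)[C@@H](O[Si](CC)(CC)CC)CC[C@]2(C)CC3=NOC(C)(C)[C@H]3C[C@H]21
F12 | step 16 | 4α-acetoxy-3β-triethylsilyloxy 8-keto-11-hydroxy compound (7α-H) | CC(=O)O[C@]1(C)[C@@H](O[Si](CC)(CC)CC)CC[C@]2(C)CC(=O)[C@@H](C(C)(C)O)C[C@H]21
F13 | step 16 | 4α-acetoxy-3β-triethylsilyloxy-11-hydroxy 6-en-8-one | CC(=O)O[C@]1(C)[C@@H](O[Si](CC)(CC)CC)CC[C@]2(C)CC(=O)C(C(C)(C)O)=C[C@H]21
F14 | step 16 | 4α-acetoxy-3β,11-dihydroxy 6-en-8-one | CC(=O)O[C@]1(C)[C@@H](O)CC[C@]2(C)CC(=O)C(C(C)(C)O)=C[C@H]21
F15 | step 17 | C7=C8 trimethylsilyl enol ether of 27 with C11 trimethylsilyl ether | CC(=O)O[C@]1(C)[C@@H](OC(=O)[C@@]3(C)O[C@@H]3C)CC[C@]2(C)CC(O[Si](C)(C)C)=C(C(C)(C)O[Si](C)(C)C)C[C@H]21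
F16 | step 17 | C11 trimethylsilyl ether of 28 | CC(=O)O[C@]1(C)[C@@H](OC(=O)[C@@]3(C)O[C@@H]3C)CC[C@]2(C)CC(=O)C(C(C)(C)O[Si](C)(C)C)=C[C@H]21
A1 | alternative 1 | 2-(tert-butyldimethylsilyloxy)buta-1,3-diene | C=CC(=C)O[Si](C)(C)C(C)(C)C
A2 | alternative 1 | methyl 2-methyl-6-oxocyclohex-1-ene-1-carboxylate | COC(=O)C1=C(C)CCCC1=O
A3 | alternative 1 | cis-fused Diels–Alder adduct (10β-methyl, 5β-methoxycarbonyl, C4 ketone, C7=C8 silyl enol ether) | O=C1CCC[C@]2(C)CC(O[Si](C)(C)C(C)(C)C)=CC[C@@]21C(=O)OC
A4 | alternative 2 | germacrone | C/C1=C\CC/C(C)=C/CC(=C(C)C)C(=O)C1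
A5 | alternative 2 | trans-eudesma-3,7(11)-dien-8-one (5α-H, 10β-methyl) | CC1=CCC[C@]2(C)CC(=O)C(=C(C)C)C[C@H]21
A6 | alternative 3 | (3S,6E)-3-(tert-butyldimethylsilyloxy)-10-chloro-6-methylundeca-6,10-dien-2-one | CC(=O)[C@@H](O[Si](C)(C)C(C)(C)C)CC/C(C)=C/CCC(Cl)=C
A7 | alternative 3 | trans-decalin with 4α-hydroxy-4β-methyl, 3β-(tert-butyldimethylsilyloxy), 10β-methyl and C8 ketone | O[C@]1(C)[C@@H](O[Si](C)(C)C(C)(C)C)CC[C@]2(C)CC(=O)CC[C@H]21
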